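(All runs are simulated with made-up constants; noise was put on by code.)

Late in the larch run, one of two earlier flasks of electrophile with nucleophile, the loss of electrophile has slowed: it drops 19 percentage points in the first 15.0 min but 8 points in the last 20.0 min.

| setting | larch | elm | theta | gamma |
|---|---|---|---|---|
| electrophile | 13 mM | 13 mM | 13 mM | 13 mM |
| nucleophile | 17 mM | 21 mM | 13.0 mM | 26.0 mM |
| remark | run made earlier | run made earlier |  |  |
| time |  |  | 1.0 h | 1.0 h |

| run | time / min | electrophile / % | target / % |
|---|---|---|---|
| larch | 5.00 | 95 | 7 |
| larch | 15.0 | 81 | 12 |
| larch | 30.0 | 68 | 18 |
| larch | 40.0 | 59 | 26 |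
| larch | 60.0 | 51 | 25 |
| elm | 5.00 | 92 | 8 |
| elm | 10.0 | 85 | 15 |
| elm | 15.0 | 80 | 15 |
| elm | 30.0 | 61 | 25 |
| elm | 60.0 | 44 | 36 |

(readings scatter by 2 percentage points)



* part of the electrophile that has reacted at the end, theta
* part of the electrophile that has reacted at the end, gamma
* what raising the concentration of nucleophile from its lowest to its highest value here does to the part of the electrophile that has reacted (changes below 5 percentage points count as none) (no change / it falls / it rises)

The reckoning here reads the flask as one electrophile using one nucleophile. The rate of loss is then the start rate (initial rate) times the fraction of electrophile left times the fraction of nucleophile left. Summing that slowing back from the last readings gives larch a start rate of 0.866 h⁻¹ and elm 1.04 h⁻¹, in fractions of the charge. Their ratio, 1.20, reads close to the nucleophile ratio, 1.24, so the start rate is taken to scale with the nucleophile charge.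

Scaled so, theta starts at 0.652 h⁻¹. Start rate times time gives 65.2 % of the charge. That figure is the start budget, the loss the time holds at an unslowed rate. Theta's charges are equal, so this reckoning keeps the two factors equal and the rate falls with their square. Each factor is reckoned to end at 0.605, together 0.366 of the start rate. The mean rate is the start rate divided by one plus the budget, so the reacted part is budget over one plus budget: 39.5 %.

Gamma has twice the budget, 130 %. Its electrophile is the limiting reagent, so its nucleophile factor falls more gently, and the same reckoning gives 64.8 %. That is a rise of 25 points.

The forecast gives 39 % (34 % to 50 %) for theta, 64 % (54 % to 72 %) for gamma, and "it rises": “A nucleophile-independent side path would compress this gap, so the ranges are wide.”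

The flasks give 40.0 % for theta and 65.2 % for gamma; on the trend, it rises, by 25 points.

    electrophile + nucleophile → acid set free + target (k = 0.790 M⁻¹ min⁻¹)
    nucleophile + acid set free ⇌ protonated nucleophile, settled at all times (K = 3.40 × 10⁵ M⁻¹)
    electrophile + target → side product (k = 1.10 M⁻¹ min⁻¹)

The gap of 25 points between gamma and theta is mainly due to the difference in nucleophile charge. Theta's budget of 65.2 % gives 39.5 % against 40.0 %, yet theta keeps 39 % of its nucleophile free at 1.00 h, against the reckoned 60.5 %. Two steps outside the budget pull opposite ways in theta: the turning of electrophile + target into side product supplies 8.5 points of the reacted part, while the pairing of nucleophile with acid set free holds back 6.8 points. For theta left until 4.0 h, the budget grows to 261 % and gives 72.3 %, and that flask stands at 74.4 %.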